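**Strategy.** The route rests on forming the C1–C6 bond of each trimethylcyclohexene end ring. This bond joins the gem-dimethyl quaternary carbon C1 to ring carbon C6, which carries the exocyclic C6=C7 double bond of the retro-polyene. One formate-terminated intramolecular Heck reaction closes the ring, creates the quaternary centre (the alkene CH2 becomes the second C1 methyl) and carries the preset alkenyl iodide geometry into the 6E alkylidene. Its precursor is an acyclic (2Z,4Z)-3-iodo-2,4-dienol with a silylated (S)-carbinol and a methallyl terminus. Two copies of the derived C14 aldehyde are then joined to a C12 tetraenyl bisphosphonate and desilylated.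

Key step: step 7

Assumption: carotenoid numbering is used for the end group (C1 = CMe2, C3 = carbinol carbon, C5 = methyl-bearing ring alkene carbon, C6 = ring carbon of the exocyclic alkene, C7 and C8 = first chain carbons), and "(−)-Ipc2BOMe" means the enantiomer made from (+)-α-pinene.

**Step 1**
Reactants: 1 but-2-yn-1-ol
Product: 3 (Z)-3-iodobut-2-en-1-ol, via cyclic vinylalanate 2 (not isolated)
Conditions: NaAlH2(OCH2CH2OCH3)2, THF, 0 °C → rt; then I2, THF, −78 → 0 °C
Reagents that add atoms: iodine, II
Why: Alkoxide-directed trans-hydroalumination of the propargylic alcohol delivers hydride to C2 and aluminium to C3 within a five-membered alanate, and iodinolysis of the C–Al bond with retention should give the (Z)-3-iodo allylic alcohol as one regio- and stereoisomer.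

**Step 2**
Reactants: 3 (Z)-3-iodobut-2-en-1-ol
Product: 4 (Z)-3-iodobut-2-enal
Conditions: MnO2 (activated, excess), CH2Cl2, rt, dark; used directly
Reagents that add atoms: none
Why: Allylic oxidation with activated MnO2 is selective for the primary allylic alcohol under neutral conditions, so the alkenyl iodide and its Z geometry should be preserved.

**Step 3**
Reactants: 4 (Z)-3-iodobut-2-enal; 5 (2-methylprop-2-en-1-yl)magnesium chloride
Product: 8 (4S,5Z)-6-iodo-2-methylhepta-1,5-dien-4-ol, via B-methallyldiisopinocampheylborane 6 (not isolated), via diisopinocampheylborinate ester 7 (not isolated)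
Conditions: (−)-Ipc2BOMe [from (+)-α-pinene], 5, Et2O, −78 °C → rt; then 4, −78 °C; then NaOH, H2O2, 0 °C → rt
Reagents that add atoms: none
Why: Brown asymmetric methallylboration, in which the borane formed from 5 adds through a chair-like six-membered transition state whose isopinocampheyl groups direct the methallyl group to the Si face of the aldehyde and so set the (S)-carbinol (the future C3), after which alkaline peroxide cleaves the borinate.

**Step 4**
Reactants: 8 (4S,5Z)-6-iodo-2-methylhepta-1,5-dien-4-ol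
Product: 9 tert-butyl{[(4S,5Z)-6-iodo-2-methylhepta-1,5-dien-4-yl]oxy}dimethylsilane
Conditions: TBSCl, imidazole, DMF, rt
Reagents that add atoms: tert-butyldimethylsilyl chloride, CC(C)(C)[Si](C)(C)Cl
Why: Imidazole-promoted silylation of the secondary alcohol gives a tert-butyldimethylsilyl ether that should tolerate the later hydride, palladium, ylide and amide-base conditions and is removed only at the end.

**Step 5**
Reactants: 9 tert-butyl{[(4S,5Z)-6-iodo-2-methylhepta-1,5-dien-4-yl]oxy}dimethylsilane; 10 prop-2-yn-1-ol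
Product: 11 (4Z,6S)-6-(tert-butyldimethylsilyloxy)-4,8-dimethylnona-4,8-dien-2-yn-1-ol
Conditions: Pd(PPh3)2Cl2 (cat.), CuI (cat.), Et3N, THF, rt
Reagents that add atoms: none
Why: Sonogashira coupling of an alkenyl iodide with a terminal alkyne proceeds with retention of alkene geometry, so the alkyne ends cis to the carbinol carbon as the later ring requires.

**Step 6**
Reactants: 11 (4Z,6S)-6-(tert-butyldimethylsilyloxy)-4,8-dimethylnona-4,8-dien-2-yn-1-ol
Product: 13 (2Z,4Z,6S)-6-(tert-butyldimethylsilyloxy)-3-iodo-4,8-dimethylnona-2,4,8-trien-1-ol, via cyclic dienylalanate 12 (not isolated)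
Conditions: NaAlH2(OCH2CH2OCH3)2, THF, 0 °C → rt; then I2, THF, −78 → 0 °C
Reagents that add atoms: iodine, II
Why: The same hydroxyl-directed trans-hydroalumination–iodination places iodine on the alkyne carbon remote from oxygen and cis to CH2OH, while the silyl ether and the unactivated alkenes are inert to the alanate.

**Step 7**
Reactants: 13 (2Z,4Z,6S)-6-(tert-butyldimethylsilyloxy)-3-iodo-4,8-dimethylnona-2,4,8-trien-1-ol
Product: 14 (E)-2-[(4S)-4-(tert-butyldimethylsilyloxy)-2,6,6-trimethylcyclohex-2-en-1-ylidene]ethanol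
Conditions: Pd(OAc)2 (10 mol %), PPh3 (25 mol %), HCO2Na (1.5 equiv), Et4NCl, DMF (0.02 M, degassed), 80 °C
Reagents that add atoms: none
Why: Oxidative addition of the C6–I bond to zerovalent palladium (from Pd(OAc)2 and PPh3) gives a dienylpalladium iodide with retention of geometry, syn-carbopalladation of the 1,1-disubstituted alkene joins C6 to its substituted carbon (the future C1), and the neopentyl alkylpalladium, which has no β-hydrogen, exchanges iodide for formate, loses CO2 and reductively eliminates C–H so that the former =CH2 becomes the second C1 methyl. The closest known reaction type is the formate-terminated (reductive) intramolecular Heck cyclisation of aryl and alkenyl iodides onto methallyl groups, which delivers gem-dimethyl quaternary carbons. The one ring closed is the six-membered carbocycle, formed in the 6-exo-trig mode through the C1–C6 bond. No stereocentre is created: C1 carries two identical methyl groups, C3 passes through unchanged and the 6E geometry is that of the alkenyl iodide. The step needs exo rather than 7-endo insertion, and cyclisation ahead of hydride capture of the dienylpalladium or 3-exo attack of the alkylpalladium on C6=C7; the (Z)-C4=C5 alkene holds C6 next to the methallyl alkene, high dilution with sparingly soluble HCO2Na keeps hydride delivery slow before insertion, and the lack of a β-hydrogen leaves formate capture as the fastest outlet afterwards.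

**Step 8**
Reactants: 14 (E)-2-[(4S)-4-(tert-butyldimethylsilyloxy)-2,6,6-trimethylcyclohex-2-en-1-ylidene]ethanol
Product: 15 (E)-2-[(4S)-4-(tert-butyldimethylsilyloxy)-2,6,6-trimethylcyclohex-2-en-1-ylidene]acetaldehyde
Conditions: MnO2 (activated, excess), CH2Cl2, rt
Reagents that add atoms: none
Why: Allylic oxidation with MnO2 converts the primary dienylic alcohol into the aldehyde without touching the silyl ether, and the 6E aldehyde has C8 remote from C5 and so cannot undergo oxa-electrocyclisation.

**Step 9**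
Reactants: 15 (E)-2-[(4S)-4-(tert-butyldimethylsilyloxy)-2,6,6-trimethylcyclohex-2-en-1-ylidene]acetaldehyde; 16 2-(triphenyl-λ5-phosphanylidene)propanal
Product: 17 (2E,4E)-4-[(4S)-4-(tert-butyldimethylsilyloxy)-2,6,6-trimethylcyclohex-2-en-1-ylidene]-2-methylbut-2-enal
Conditions: 16 (1.3 equiv), toluene, 80 °C
Reagents that add atoms: none
Why: Wittig reaction with the stabilised formyl ylide is E-selective and should stop after one homologation because the 2-methyl-enal product is much less electrophilic than 15.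

**Step 10**
Reactants: 18 (E)-3-methylpent-2-en-4-yn-1-ol
Product: 19 (2E,4E)-3-methyl-5-(tributylstannyl)penta-2,4-dien-1-ol
Conditions: Bu3SnH, Pd(PPh3)2Cl2 (cat.), THF, 0 °C → rt
Reagents that add atoms: tributyltin hydride, CCCC[SnH](CCCC)CCCC
Why: Palladium-catalysed hydrostannation of the terminal alkyne is a syn addition that places tin at the unhindered terminus, giving the (E)-alkenylstannane, and any internal regioisomer can be removed by chromatography.

**Step 11**
Reactants: 19 (2E,4E)-3-methyl-5-(tributylstannyl)penta-2,4-dien-1-ol (2 equiv)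
Product: 21 (2E,4E,6E,8E)-3,8-dimethyldeca-2,4,6,8-tetraene-1,10-diol, via (2E,4E)-5-iodo-3-methylpenta-2,4-dien-1-ol 20 (not isolated)
Conditions: I2 (0.5 equiv), Et2O, 0 °C; then Pd(MeCN)2Cl2 (cat.), DMF, rt
Reagents that add atoms: none
Why: Iododestannylation of half of 19 with retention, followed by Stille coupling of the resulting alkenyl iodide with the remaining stannane, joins two identical C6 units at C15–C15' with all four double bonds E.

**Step 12**
Reactants: 21 (2E,4E,6E,8E)-3,8-dimethyldeca-2,4,6,8-tetraene-1,10-diol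
Product: 22 (2E,4E,6E,8E)-1,10-dibromo-3,8-dimethyldeca-2,4,6,8-tetraene
Conditions: PBr3, Et2O, −10 °C, dark; used crude
Reagents that add atoms: phosphorus tribromide, BrP(Br)Br
Why: Bromination of primary allylic alcohols with PBr3 proceeds by SN2 displacement of the phosphite ester, and the fully conjugated primary dibromide is the thermodynamically favoured allylic isomer.

**Step 13**
Reactants: 22 (2E,4E,6E,8E)-1,10-dibromo-3,8-dimethyldeca-2,4,6,8-tetraene
Product: 23 tetraethyl [(2E,4E,6E,8E)-3,8-dimethyldeca-2,4,6,8-tetraene-1,10-diyl]bis(phosphonate)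
Conditions: P(OEt)3 (excess), 100 °C, EtBr distilled off
Reagents that add atoms: triethyl phosphite, CCOP(OCC)OCC
Why: Michaelis–Arbuzov reaction of the primary allylic bromides with triethyl phosphite should give the bisphosphonate, driven by loss of ethyl bromide.

**Step 14**
Reactants: 23 tetraethyl [(2E,4E,6E,8E)-3,8-dimethyldeca-2,4,6,8-tetraene-1,10-diyl]bis(phosphonate); 17 (2E,4E)-4-[(4S)-4-(tert-butyldimethylsilyloxy)-2,6,6-trimethylcyclohex-2-en-1-ylidene]-2-methylbut-2-enal (2 equiv)
Product: 25 (3S,3'S,6E,6'E,all-E)-3,3'-bis(tert-butyldimethylsilyloxy)-4',5'-didehydro-4,5'-retro-β,β-carotene, via C26 monophosphonate 24 (not isolated)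
Conditions: NaN(SiMe3)2 (1.0 equiv), THF, −78 °C; 17 (1.0 equiv), −78 → 0 °C; then NaN(SiMe3)2 (1.0 equiv), −78 °C; 17 (1.05 equiv), −78 °C → rt
Reagents that add atoms: none
Why: Horner–Wadsworth–Emmons olefination of the allylic phosphonate carbanions with the enal is E-selective at the new C10=C11 and C10'=C11' bonds, and forming each anion with one equivalent of amide base before the aldehyde is added should keep free base away from the allylic C3–H.

**Step 15**
Reactants: 25 (3S,3'S,6E,6'E,all-E)-3,3'-bis(tert-butyldimethylsilyloxy)-4',5'-didehydro-4,5'-retro-β,β-carotene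
Product: 26 (3S,3'S,6E,6'E,all-E)-4',5'-didehydro-4,5'-retro-β,β-carotene-3,3'-diol (eschscholtzxanthin)
Conditions: Bu4NF, AcOH, THF, 0 °C → rt, dark
Reagents that add atoms: none
Why: Fluoride-mediated desilylation buffered with acetic acid should remove both silyl groups without the acid or strong base that the allylic C3 alcohols and the retro-polyene would not tolerate.

**Compound list**

1 | but-2-yn-1-ol | CC#CCO | starting material
2 | sodium 2,2-bis(2-methoxyethoxy)-3-methyl-2,5-dihydro-1,2-oxaaluminol-2-uide (cyclic vinylalanate) | [Na+].COCCO[Al-]1(OCCOC)OCC=C1C | intermediate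
3 | (Z)-3-iodobut-2-en-1-ol | C/C(I)=C/CO | intermediate
4 | (Z)-3-iodobut-2-enal | C/C(I)=C/C=O | intermediate
5 | (2-methylprop-2-en-1-yl)magnesium chloride (THF solution) | C=C(C)C[Mg]Cl | starting material
6 | (2-methylprop-2-en-1-yl)bis[(1R,2S,3R,5R)-2,6,6-trimethylbicyclo[3.1.1]heptan-3-yl]borane | C=C(C)CB([C@@H]1C[C@@H]2C[C@H]([C@H]1C)C2(C)C)[C@@H]1C[C@@H]2C[C@H]([C@H]1C)C2(C)C | intermediate
7 | (4S,5Z)-6-iodo-2-methylhepta-1,5-dien-4-yl bis[(1R,2S,3R,5R)-2,6,6-trimethylbicyclo[3.1.1]heptan-3-yl]borinate | C/C(I)=C/[C@@H](OB([C@@H]1C[C@@H]2C[C@H]([C@H]1C)C2(C)C)[C@@H]1C[C@@H]2C[C@H]([C@H]1C)C2(C)C)CC(C)=C | intermediate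
8 | (4S,5Z)-6-iodo-2-methylhepta-1,5-dien-4-ol | C/C(I)=C/[C@@H](O)CC(C)=C | intermediate
9 | tert-butyl{[(4S,5Z)-6-iodo-2-methylhepta-1,5-dien-4-yl]oxy}dimethylsilane | C/C(I)=C/[C@@H](O[Si](C)(C)C(C)(C)C)CC(C)=C | intermediate
10 | prop-2-yn-1-ol | C#CCO | starting material
11 | (4Z,6S)-6-(tert-butyldimethylsilyloxy)-4,8-dimethylnona-4,8-dien-2-yn-1-ol | OCC#C/C(C)=C\[C@@H](O[Si](C)(C)C(C)(C)C)CC(C)=C | intermediate
12 | sodium 3-[(2Z,4S)-4-(tert-butyldimethylsilyloxy)-6-methylhepta-2,6-dien-2-yl]-2,2-bis(2-methoxyethoxy)-2,5-dihydro-1,2-oxaaluminol-2-uide (cyclic dienylalanate) | [Na+].COCCO[Al-]1(OCCOC)OCC=C1/C(C)=C\[C@@H](O[Si](C)(C)C(C)(C)C)CC(C)=C | intermediate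
13 | (2Z,4Z,6S)-6-(tert-butyldimethylsilyloxy)-3-iodo-4,8-dimethylnona-2,4,8-trien-1-ol | OC/C=C(I)/C(C)=C\[C@@H](O[Si](C)(C)C(C)(C)C)CC(C)=C | intermediate
14 | (E)-2-[(4S)-4-(tert-butyldimethylsilyloxy)-2,6,6-trimethylcyclohex-2-en-1-ylidene]ethanol | CC1=C[C@@H](O[Si](C)(C)C(C)(C)C)CC(C)(C)\C1=C/CO | intermediate
15 | (E)-2-[(4S)-4-(tert-butyldimethylsilyloxy)-2,6,6-trimethylcyclohex-2-en-1-ylidene]acetaldehyde | CC1=C[C@@H](O[Si](C)(C)C(C)(C)C)CC(C)(C)\C1=C/C=O | intermediate
16 | 2-(triphenyl-λ5-phosphanylidene)propanal | CC(C=O)=P(c1ccccc1)(c1ccccc1)c1ccccc1 | starting material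
17 | (2E,4E)-4-[(4S)-4-(tert-butyldimethylsilyloxy)-2,6,6-trimethylcyclohex-2-en-1-ylidene]-2-methylbut-2-enal | CC1=C[C@@H](O[Si](C)(C)C(C)(C)C)CC(C)(C)\C1=C/C=C(C)/C=O | intermediate
18 | (E)-3-methylpent-2-en-4-yn-1-ol | C#C/C(C)=C/CO | starting material
19 | (2E,4E)-3-methyl-5-(tributylstannyl)penta-2,4-dien-1-ol | CCCC[Sn](CCCC)(CCCC)/C=C/C(C)=C/CO | intermediate
20 | (2E,4E)-5-iodo-3-methylpenta-2,4-dien-1-ol | I/C=C/C(C)=C/CO | intermediate
21 | (2E,4E,6E,8E)-3,8-dimethyldeca-2,4,6,8-tetraene-1,10-diol | OC/C=C(C)/C=C/C=C/C(C)=C/CO | intermediate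
22 | (2E,4E,6E,8E)-1,10-dibromo-3,8-dimethyldeca-2,4,6,8-tetraene | BrC/C=C(C)/C=C/C=C/C(C)=C/CBr | intermediate
23 | tetraethyl [(2E,4E,6E,8E)-3,8-dimethyldeca-2,4,6,8-tetraene-1,10-diyl]bis(phosphonate) | CCOP(=O)(OCC)C/C=C(C)/C=C/C=C/C(C)=C/CP(=O)(OCC)OCC | intermediate
24 | diethyl {(2E,4E,6E,8E,10E,12E,14E)-14-[(4S)-4-(tert-butyldimethylsilyloxy)-2,6,6-trimethylcyclohex-2-en-1-ylidene]-3,8,12-trimethyltetradeca-2,4,6,8,10,12-hexaen-1-yl}phosphonate (C26 monophosphonate) | CC1=C[C@@H](O[Si](C)(C)C(C)(C)C)CC(C)(C)\C1=C/C=C(C)/C=C/C=C(C)/C=C/C=C/C(C)=C/CP(=O)(OCC)OCC | intermediate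
25 | (3S,3'S,6E,6'E,all-E)-3,3'-bis(tert-butyldimethylsilyloxy)-4',5'-didehydro-4,5'-retro-β,β-carotene | CC1=C[C@@H](O[Si](C)(C)C(C)(C)C)CC(C)(C)\C1=C/C=C(C)/C=C/C=C(C)/C=C/C=C/C(C)=C/C=C/C(C)=C/C=C1/C(C)=C[C@@H](O[Si](C)(C)C(C)(C)C)CC1(C)C | intermediate
26 | (3S,3'S,6E,6'E,all-E)-4',5'-didehydro-4,5'-retro-β,β-carotene-3,3'-diol (eschscholtzxanthin) | CC1=C[C@@H](O)CC(C)(C)\C1=C/C=C(C)/C=C/C=C(C)/C=C/C=C/C(C)=C/C=C/C(C)=C/C=C1/C(C)=C[C@@H](O)CC1(C)C | target

**Step count and risks**

Total steps: 15. Longest linear sequence: 11 steps (steps 1–9, 14 and 15, from but-2-yn-1-ol); the C12 branch (steps 10–13) joins at step 14.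

Steps most likely to fail:

1. Step 7 (reductive Heck closure). The risk is hydride transfer from formate to the dienylpalladium before the alkene has inserted, which would give the uncyclised deiodinated trienol, or slow insertion at the hindered alkene. The fallback sets out from 13 and separates ring closure from reduction. A palladium-catalysed iodine-atom-transfer cyclisation (carboiodination; Pd(P(t-Bu)3)2 cat., toluene, 100 °C, no hydride source) should close the same C1–C6 bond and end by C–I reductive elimination. This would give the neopentyl iodide (Z)-2-[(4S,6RS)-4-(tert-butyldimethylsilyloxy)-6-(iodomethyl)-2,6-dimethylcyclohex-2-en-1-ylidene]ethanol F1, with CH2OH still cis to the quaternary carbon and both C6 epimers acceptable. Radical deiodination (Bu3SnH, AIBN, benzene, 80 °C, high tin hydride concentration) then turns CH2I into the second methyl, removes the extra stereocentre and returns to 14.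

2. Step 14 (double Horner–Wadsworth–Emmons union). The risk is proton abstraction at the allylic C3–H or elsewhere in the base-sensitive retro-polyenal by the carbanions, a stalled second olefination, or loss of E-selectivity. The fallback sets out from 21 and uses 17 unchanged. Treating 21 with PPh3·HBr (MeOH, rt) should give [(2E,4E,6E,8E)-3,8-dimethyldeca-2,4,6,8-tetraene-1,10-diyl]bis(triphenylphosphonium) dibromide F2. A double Wittig reaction with 17 in 1,2-epoxybutane/EtOH at reflux generates the ylide without added strong base. Thermal equilibration of any 10Z isomers (heptane, reflux) then returns to 25.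

3. Step 9 (formyl-ylide Wittig homologation). The risk is a second condensation of the product enal with the ylide and geometric drift at C6=C7 during prolonged heating. The fallback sets out from 15. Horner–Wadsworth–Emmons reaction with triethyl 2-phosphonopropionate (NaH, THF, 0 °C) should give ethyl (2E,4E)-4-[(4S)-4-(tert-butyldimethylsilyloxy)-2,6,6-trimethylcyclohex-2-en-1-ylidene]-2-methylbut-2-enoate F3, which cannot react further. Reduction with i-Bu2AlH (CH2Cl2, −78 °C) gives (2E,4E)-4-[(4S)-4-(tert-butyldimethylsilyloxy)-2,6,6-trimethylcyclohex-2-en-1-ylidene]-2-methylbut-2-en-1-ol F4, and MnO2 oxidation (CH2Cl2, rt) returns to 17.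

**Further compounds**

F1 | step 7 | (Z)-2-[(4S,6RS)-4-(tert-butyldimethylsilyloxy)-6-(iodomethyl)-2,6-dimethylcyclohex-2-en-1-ylidene]ethanol | CC1=C[C@@H](O[Si](C)(C)C(C)(C)C)CC(C)(CI)\C1=C/CO
F2 | step 14 | [(2E,4E,6E,8E)-3,8-dimethyldeca-2,4,6,8-tetraene-1,10-diyl]bis(triphenylphosphonium) dibromide | [Br-].[Br-].c1ccccc1[P+](c1ccccc1)(c1ccccc1)C/C=C(C)/C=C/C=C/C(C)=C/C[P+](c1ccccc1)(c1ccccc1)c1ccccc1
F3 | step 9 | ethyl (2E,4E)-4-[(4S)-4-(tert-butyldimethylsilyloxy)-2,6,6-trimethylcyclohex-2-en-1-ylidene]-2-methylbut-2-enoate | CC1=C[C@@H](O[Si](C)(C)C(C)(C)C)CC(C)(C)\C1=C/C=C(C)/C(=O)OCC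
F4 | step 9 | (2E,4E)-4-[(4S)-4-(tert-butyldimethylsilyloxy)-2,6,6-trimethylcyclohex-2-en-1-ylidene]-2-methylbut-2-en-1-ol | CC1=C[C@@H](O[Si](C)(C)C(C)(C)C)CC(C)(C)\C1=C/C=C(C)/CO
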